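## The problem

Target 22 is two identical 7-acetyl-3,6,8-trihydroxy-4,4-dimethylnaphthalen-1(4H)-one units joined through one methylene carbon at C2 of each half. The synthesis therefore reduces to the monomer 20 and a single bridging event. There is no stereocentre, so the difficulty is substitution pattern and oxidation level, not configuration. Ring B is an enolised cyclic 1,3-dione (C1 ketone, C3 enol) with a quaternary gem-dimethyl carbon at C4 and a nucleophilic C2. Ring A is a pentasubstituted benzene with C6–OH, C7–acetyl and C8–OH in a row and hydrogen only at C5. An acetyl group between two oxygens is the position least accessible to electrophilic acylation of a resorcinol, because C5 would compete. The free acylresorcinol and the β-diketone enol are acidic, chelating and easily oxidised. A methylene-bis(1,3-dione) can also fragment by retro-Michael reaction in strong base or cyclodehydrate in hot strong acid, so these groups should be unveiled late and the bridge made last under near-neutral conditions. The enabling feature is the array C8a–C8(OH)–C7(carbon)–C6(O)–C5(H)–C4a of ring A. A vinylketene (supplying C4a, C5, C8, C8a) and an oxygen-substituted alkyne (supplying C6, C7) assemble exactly this array, so the fusion carbons can be the alkene of a cyclohexene that already carries C4 and the C3 oxygen.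

## Retrosynthesis

**22 to 20 and 21.** The two C2–CH2 bonds are cut, giving two molecules of monomer 20 and formaldehyde 21. The symmetry of 22 makes this the obvious first cut and halves the problem. The forward reaction is a Knoevenagel–Michael sequence at the most acidic carbon of 20. It has to discriminate C2 from the single aromatic CH (C5), which the peri gem-dimethyl group shields.

**20 to 18.** No skeletal bond is cut; four masked functions are removed. In 18 the acetyl group and the C3 carbonyl are both dioxolanes, the C6 oxygen is a triisopropylsilyl ether and the C8 oxygen an acetate. Fluoride followed by aqueous acid should remove all four in one flask. Keeping ring A masked until this point protects the acylresorcinol from every oxidising or basic step.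

**18 to 17 to 16.** The C1 carbonyl is traced back to a benzylic methylene (17), and the acetate to the free C8 phenol (16). The neighbouring option was to carry a free C3 ketone, dehydrogenate C1–C2, epoxidise the enone and isomerise the epoxy ketone. That costs three steps and needs a free, enolisable ring ketone from the start. With C3 as a ketal, C1 is the only benzylic C–H position, is activated by the para C6 silyloxy group, and should be oxidised in one step with no acidic C2 to over-oxidise. The phenol must be capped first because peroxyl radicals oxidise free phenols.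

**16 to 7 and 11 (key disconnection).** Four bonds of ring A are cut: C4a–C5, C5–C6, C7–C8 and C8–C8a. This leaves diazo ketone 7, which holds ring B with C4 and the masked C3 oxygen, and siloxyalkyne 11, which holds C6, C7 and the masked acetyl group. Against stepwise functionalisation of a preformed arene, this places the acetyl carbon between the two oxygens by construction and leaves hydrogen at C5. The forward reaction must form the [2+2] adduct in one orientation only; the polarisation of the siloxyalkyne secures this.

**7 to 5 to 3 to 2 to 1.** The diazo group comes from the methyl ketone 5 by diazo transfer. The acetyl group comes from the enol triflate 3 by cross-coupling, and 3 from the monoketal 2 of commercial dione 1. The dione supplies C4 with both methyl groups, C3 with its oxygen and four further ring carbons in the correct order. The ring ketone is carried as its dioxolane rather than free. This leaves the acetyl methyl as the only enolisable position in 5, so the diazo transfer cannot go astray, and it allows the single-step C1 oxidation later.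

**11 to 9 to 8.** The C–O bond of the siloxyalkyne is cut back to terminal alkyne 9, the ketal of commercial but-3-yn-2-one 8. Oxidation of the acetylide to the ynolate and O-silylation is a two-operation, one-flask way to the triisopropylsiloxyalkyne.

## Roads not taken

**Alternative 1:** Four C4–methyl bonds are cut, leading from the tetra-O-methyl ether A2 of the target back to the methylene-bridged bis(naphthalene-1,3-diol) A1. Forward, A1 would be C-methylated twice at each C4 with alkoxide base and a methyl electrophile, dearomatising both rings B and creating both quaternary carbons in one flask. Demethylation of A2 would then give 22.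
- Merits: very convergent, all aromatic chemistry up to the last stage, no photochemistry or diazo compound, and potentially the shortest route.
- Weak points: each half of A1 offers two hydroxyl oxygens and the already substituted C2 as competing nucleophilic sites. Four C-alkylations must all go to C4, so mixtures of O-methyl, C2-quaternised and partly methylated products are likely. The methylene bridge is exposed to strong base, and four aryl methyl ethers must finally be cleaved beside two sensitive enolised diones.
- Comparison: this road is better in convergence and step count. The chosen plan sets against it a gem-dimethyl carbon bought ready-made in 1 and a ring construction whose regiochemistry is not left to competition among nucleophilic sites.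

**Alternative 2:** The bonds C8a–C4a and C6–C5 are cut. Forward, the silyl dienol ether A3 would undergo an intramolecular Diels–Alder addition of its terminal alkyne to the cyclohexadiene. Cycloreversion with loss of the two-carbon bridge would aromatise ring A, closing ring B and giving A4 after desilylation.
- Merits: one thermal step forms ring B and aromatises ring A, and ring B emerges at the final 1,3-dione oxidation level. That is better than the chosen plan, which needs a late benzylic oxidation.
- Weak points: A4 has no acetyl group at C7 and carries an ethyl ether at C6. Late acylation between the two oxygens would have to beat C5, and the ether must be cleaved. A3 requires selective enol silylation of a ring ketone beside a more acidic open-chain 1,3-diketone. The dienophile is an unactivated alkyne on a quaternary carbon, so forcing temperatures are needed.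
- Comparison: the chosen plan brings the acetyl carbon in with the alkyne and therefore has no C7/C5 question. It pays with protecting groups and one oxidation.

**Alternative 3:** The bonds C4a–C5 and C7–C8 are cut. Forward, the dianion of pentane-2,4-dione A6 would add through its terminal carbon to the symmetric dienone A5 with loss of methoxide. Its central carbon would then attack the neighbouring ester, closing and aromatising ring A to give A7. Hydrolysis and decarboxylation of A7 would lead to 20 and the same final bridging.
- Merits: one anionic step from a cheap diketone delivers the C6 hydroxyl, C7 acetyl, C8 hydroxyl and C5 hydrogen, and ring B is already at its final oxidation level. It needs no photochemistry, tin or ring-A protecting groups, and would be shorter and more redox-economical than the chosen plan.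
- Weak points: A5 is a fully substituted cross-conjugated dienone that must first be made. The hard dianion must prefer addition–elimination at the hindered carbon next to the quaternary centre over 1,2-addition or acylation at either ester. The second bond must form through carbon, not oxygen, and the two equivalent sites of A5 invite double addition.
- Comparison: the chosen plan sets against the shorter count a ring-forming reaction of established scope with regiochemistry fixed by alkyne polarisation, and precursors made by standard reactions.

Key step: step 7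

Assumption (remark on the chemistry): 22 is achiral. The transient intermediates 13 and 15 and the fallback alcohol F5 each carry one stereocentre and are racemic, so their SMILES carry no configuration. F1–F3 are mixtures of alkene isomers.

## Route

Step 1
Reactants: 1 2,2-dimethylcyclohexane-1,3-dione
Product: 2 6,6-dimethyl-1,4-dioxaspiro[4.5]decan-7-one
Conditions: ethylene glycol (1.1 equiv), p-TsOH (cat.), benzene, reflux, Dean–Stark
Reagents that add atoms: ethylene glycol OCCO
Why: Acid-catalysed ketalisation with azeotropic water removal; the second carbonyl is flanked by the quaternary carbon and the new dioxolane and is ketalised much more slowly, so one equivalent of glycol should stop at the monoketal.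

Step 2
Reactants: 2 6,6-dimethyl-1,4-dioxaspiro[4.5]decan-7-one
Product: 3 6,6-dimethyl-1,4-dioxaspiro[4.5]dec-7-en-7-yl trifluoromethanesulfonate
Conditions: KN(SiMe3)2, THF, −78 °C; then PhNTf2, −78 °C to r.t.
Reagents that add atoms: N-phenylbis(trifluoromethanesulfonimide) O=S(=O)(N(c1ccccc1)S(=O)(=O)C(F)(F)F)C(F)(F)F
Why: Enolisation can only occur toward the ring methylene (the other α-carbon is quaternary), and O-sulfonylation of the potassium enolate is the standard vinyl triflate synthesis.

Step 3
Reactants: 3 6,6-dimethyl-1,4-dioxaspiro[4.5]dec-7-en-7-yl trifluoromethanesulfonate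
Product: 5 1-(6,6-dimethyl-1,4-dioxaspiro[4.5]dec-7-en-7-yl)ethan-1-one, via ethoxyvinyl diene 4 (not isolated)
Conditions: tributyl(1-ethoxyvinyl)stannane, Pd(PPh3)4 (5 mol %), LiCl, 1,4-dioxane, 90 °C; then 1 M aq. HCl, THF, 0 °C, short contact
Reagents that add atoms: tributyl(1-ethoxyvinyl)stannane CCCC[Sn](CCCC)(CCCC)C(=C)OCC; water O
Why: Stille coupling of a vinyl triflate (oxidative addition to zerovalent palladium, chloride-assisted transmetalation, reductive elimination), then hydrolysis of the 2-ethoxydiene 4, which is protonated at its terminal carbon far faster than a dioxolane opens, so brief cold dilute acid should unmask the methyl ketone and spare the ketal.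

Step 4
Reactants: 5 1-(6,6-dimethyl-1,4-dioxaspiro[4.5]dec-7-en-7-yl)ethan-1-one
Product: 7 2-diazo-1-(6,6-dimethyl-1,4-dioxaspiro[4.5]dec-7-en-7-yl)ethan-1-one, via trifluoroacetyl diketone 6 (not isolated)
Conditions: LiN(SiMe3)2, THF, −78 °C; CF3CO2CH2CF3; then MsN3, Et3N, H2O, MeCN, r.t.
Reagents that add atoms: methanesulfonyl azide CS(=O)(=O)N=[N+]=[N-]
Why: Detrifluoroacetylative diazo transfer; the acetyl methyl is the only enolisable position, Claisen trifluoroacetylation activates it, and azide transfer with loss of the trifluoroacetyl group as its N-sulfonyl amide gives the unsaturated α-diazo ketone without the dipolar cycloaddition that spoils acid chloride/diazomethane routes.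

Step 5
Reactants: 8 but-3-yn-2-one
Product: 9 2-ethynyl-2-methyl-1,3-dioxolane
Conditions: Me3SiOCH2CH2OSiMe3, TMSOTf (cat.), CH2Cl2, −78 to −20 °C; pyridine quench
Reagents that add atoms: 1,2-bis(trimethylsilyloxy)ethane C[Si](C)(C)OCCO[Si](C)(C)C
Why: Silyl-transfer ketalisation driven by formation of hexamethyldisiloxane proceeds at low temperature and is the usual way to ketalise a conjugated ynone without conjugate addition of the diol.

Step 6
Reactants: 9 2-ethynyl-2-methyl-1,3-dioxolane
Product: 11 triisopropyl{[(2-methyl-1,3-dioxolan-2-yl)ethynyl]oxy}silane, via lithium ynolate 10 (not isolated)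
Conditions: LiN(SiMe3)2, THF, −78 °C; LiOOtBu (from tBuOOH and LiN(SiMe3)2), −78 to 0 °C; then iPr3SiOTf, −78 °C to r.t.
Reagents that add atoms: tert-butyl hydroperoxide CC(C)(C)OO; triisopropylsilyl trifluoromethanesulfonate CC(C)[Si](OS(=O)(=O)C(F)(F)F)(C(C)C)C(C)C
Why: Oxygen transfer from lithium tert-butylperoxide to the lithium acetylide gives ynolate 10, and the bulky silyl triflate traps it on oxygen to give an isolable triisopropylsiloxyalkyne; this is an established siloxyalkyne synthesis from terminal alkynes.

Step 7
Reactants: 7 2-diazo-1-(6,6-dimethyl-1,4-dioxaspiro[4.5]dec-7-en-7-yl)ethan-1-one; 11 triisopropyl{[(2-methyl-1,3-dioxolan-2-yl)ethynyl]oxy}silane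
Product: 16 1',1'-dimethyl-6'-(2-methyl-1,3-dioxolan-2-yl)-7'-[(triisopropylsilyl)oxy]-3',4'-dihydro-1'H-spiro[[1,3]dioxolane-2,2'-naphthalen]-5'-ol, via vinylketene 12 (not isolated), via vinylcyclobutenone 13 (not isolated), via dienylketene 14 (not isolated), via cyclohexadienone 15 (not isolated)
Conditions: 11 (1.5 equiv), degassed ClCH2CH2Cl, hν (254 nm, low-pressure mercury lamp), r.t.; then 80 °C in the dark
Reagents that add atoms: none
Why: Light expels dinitrogen from 7 and Wolff rearrangement moves the ring alkenyl carbon (C4a) to the diazo carbon (C5), giving vinylketene 12. Alkyne 11 then adds across the ketene C=C in a [2+2] cycloaddition: its nucleophilic carbon remote from oxygen (C7) bonds to the ketene carbonyl carbon (C8) and the siloxy carbon (C6) to C5, giving cyclobutenone 13. Reversible four-electron electrocyclic opening of 13 gives dienylketene 14, and the isomer with the ring alkene cis to the ketene is drained by six-electron disrotatory electrocyclisation between C8 and C8a; this closes ring A as cyclohexadienone 15, which tautomerises to phenol 16. This is the Danheiser benzannulation of an unsaturated α-diazo ketone with a siloxyalkyne, a known route to resorcinol monosilyl ethers. No stereocentre remains, since 13 and 15 are racemic transients. The step needs one orientation of the [2+2] addition, which the oxygen-induced polarisation of the alkyne secures, and it needs hydrogen at C5, which is the diazo CH. Clean ketene capture is helped by the excess of 11 and by the ring ketal, which leaves no second photoactive carbonyl. Heating after irradiation should convert any remaining 13.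

Step 8
Reactants: 16 1',1'-dimethyl-6'-(2-methyl-1,3-dioxolan-2-yl)-7'-[(triisopropylsilyl)oxy]-3',4'-dihydro-1'H-spiro[[1,3]dioxolane-2,2'-naphthalen]-5'-ol
Product: 17 1',1'-dimethyl-6'-(2-methyl-1,3-dioxolan-2-yl)-7'-[(triisopropylsilyl)oxy]-3',4'-dihydro-1'H-spiro[[1,3]dioxolane-2,2'-naphthalen]-5'-yl acetate
Conditions: Ac2O, Et3N, DMAP (cat.), CH2Cl2, r.t.
Reagents that add atoms: acetic anhydride CC(=O)OC(C)=O
Why: DMAP-catalysed O-acylation caps the phenol, which peroxyl radicals would otherwise oxidise in step 9; the small acetyl group fits between the peri methylene and the dioxolane, releases no reactive electrophile on removal, and comes off with fluoride or acid at the end.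

Step 9
Reactants: 17 1',1'-dimethyl-6'-(2-methyl-1,3-dioxolan-2-yl)-7'-[(triisopropylsilyl)oxy]-3',4'-dihydro-1'H-spiro[[1,3]dioxolane-2,2'-naphthalen]-5'-yl acetate
Product: 18 1',1'-dimethyl-6'-(2-methyl-1,3-dioxolan-2-yl)-4'-oxo-7'-[(triisopropylsilyl)oxy]-3',4'-dihydro-1'H-spiro[[1,3]dioxolane-2,2'-naphthalen]-5'-yl acetate
Conditions: Rh2(cap)4 (1 mol %; cap = caprolactamate), tBuOOH (5 equiv), NaHCO3, ClCH2CH2Cl, 40 °C
Reagents that add atoms: tert-butyl hydroperoxide CC(C)(C)OO
Why: Rh2(cap)4-catalysed benzylic oxidation with tBuOOH (hydrogen abstraction by the tert-butylperoxyl radical, capture as the mixed peroxide, loss of tert-butanol) is established for tetralins; C1 of the target numbering is the only benzylic carbon bearing hydrogen and is activated by the para silyloxy group, and the C3 ketal keeps C2 non-enolisable so over-oxidation is not expected.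

Step 10
Reactants: 18 1',1'-dimethyl-6'-(2-methyl-1,3-dioxolan-2-yl)-4'-oxo-7'-[(triisopropylsilyl)oxy]-3',4'-dihydro-1'H-spiro[[1,3]dioxolane-2,2'-naphthalen]-5'-yl acetate
Product: 20 7-acetyl-3,6,8-trihydroxy-4,4-dimethylnaphthalen-1(4H)-one, via diketal diphenol 19 (not isolated)
Conditions: Bu4NF (3 equiv), THF, 0 °C to r.t.; then 3 M aq. HCl, THF, 50 °C
Reagents that add atoms: water O
Why: Fluoride cleaves the aryl silyl ether and the aryl acetate, then aqueous acid hydrolyses both dioxolanes; hydrolysis of the hindered C3 ketal, which is β to the C1 ketone, is driven by formation of the enolised, hydrogen-bonded 1,3-dione.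

Step 11
Reactants: 20 7-acetyl-3,6,8-trihydroxy-4,4-dimethylnaphthalen-1(4H)-one (two equivalents); 21 formaldehyde
Product: 22 2,2'-methylenebis[7-acetyl-3,6,8-trihydroxy-4,4-dimethylnaphthalen-1(4H)-one]
Conditions: 37% aq. HCHO (0.5 equiv), NaOAc, AcOH/EtOH, r.t. to 40 °C
Reagents that add atoms: none
Why: Knoevenagel condensation of one molecule of 20 with formaldehyde at C2 gives a 2-methylene-1,3-dione that is captured by Michael addition of a second molecule through its C2 (classic methylene-bis(1,3-dione) formation); in acetate buffer only the diketone is appreciably ionised, formaldehyde is limiting, and the lone aromatic CH at C5 is shielded by the peri gem-dimethyl group.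

## Compound list

1 | 2,2-dimethylcyclohexane-1,3-dione | CC1(C)C(=O)CCCC1=O | starting material
2 | 6,6-dimethyl-1,4-dioxaspiro[4.5]decan-7-one | CC1(C)C(=O)CCCC12OCCO2 | intermediate
3 | 6,6-dimethyl-1,4-dioxaspiro[4.5]dec-7-en-7-yl trifluoromethanesulfonate | CC1(C)C(OS(=O)(=O)C(F)(F)F)=CCCC12OCCO2 | intermediate
4 | 7-(1-ethoxyethenyl)-6,6-dimethyl-1,4-dioxaspiro[4.5]dec-7-ene (not isolated) | CCOC(=C)C1=CCCC2(OCCO2)C1(C)C | intermediate
5 | 1-(6,6-dimethyl-1,4-dioxaspiro[4.5]dec-7-en-7-yl)ethan-1-one | CC(=O)C1=CCCC2(OCCO2)C1(C)C | intermediate
6 | 1-(6,6-dimethyl-1,4-dioxaspiro[4.5]dec-7-en-7-yl)-4,4,4-trifluorobutane-1,3-dione (not isolated) | O=C(CC(=O)C(F)(F)F)C1=CCCC2(OCCO2)C1(C)C | intermediate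
7 | 2-diazo-1-(6,6-dimethyl-1,4-dioxaspiro[4.5]dec-7-en-7-yl)ethan-1-one (ethylene ketal of 2-diazo-1-(6,6-dimethyl-5-oxocyclohex-1-en-1-yl)ethan-1-one) | [N-]=[N+]=CC(=O)C1=CCCC2(OCCO2)C1(C)C | intermediate
8 | but-3-yn-2-one | CC(=O)C#C | starting material
9 | 2-ethynyl-2-methyl-1,3-dioxolane | CC1(C#C)OCCO1 | intermediate
10 | lithium 2-(2-methyl-1,3-dioxolan-2-yl)ethyn-1-olate (not isolated) | [Li+].[O-]C#CC1(C)OCCO1 | intermediate
11 | triisopropyl{[(2-methyl-1,3-dioxolan-2-yl)ethynyl]oxy}silane | CC1(C#CO[Si](C(C)C)(C(C)C)C(C)C)OCCO1 | intermediate
12 | 2-(6,6-dimethyl-1,4-dioxaspiro[4.5]dec-7-en-7-yl)ethen-1-one, the vinylketene (not isolated) | O=C=CC1=CCCC2(OCCO2)C1(C)C | intermediate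
13 | 4-(6,6-dimethyl-1,4-dioxaspiro[4.5]dec-7-en-7-yl)-2-(2-methyl-1,3-dioxolan-2-yl)-3-[(triisopropylsilyl)oxy]cyclobut-2-en-1-one, racemic (not isolated) | O=C1C(C2(C)OCCO2)=C(O[Si](C(C)C)(C(C)C)C(C)C)C1C1=CCCC2(OCCO2)C1(C)C | intermediate
14 | 4-(6,6-dimethyl-1,4-dioxaspiro[4.5]dec-7-en-7-yl)-2-(2-methyl-1,3-dioxolan-2-yl)-3-[(triisopropylsilyl)oxy]buta-1,3-dien-1-one, ring alkene cis to the ketene-bearing carbon (not isolated) | O=C=C(C1(C)OCCO1)/C(O[Si](C(C)C)(C(C)C)C(C)C)=C\C1=CCCC2(OCCO2)C1(C)C | intermediate
15 | 1',1'-dimethyl-6'-(2-methyl-1,3-dioxolan-2-yl)-7'-[(triisopropylsilyl)oxy]-3',4'-dihydro-1'H-spiro[[1,3]dioxolane-2,2'-naphthalen]-5'(4a'H)-one, racemic keto tautomer of 16 (not isolated) | O=C1C(C2(C)OCCO2)=C(O[Si](C(C)C)(C(C)C)C(C)C)C=C2C1CCC1(OCCO1)C2(C)C | intermediate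
16 | 1',1'-dimethyl-6'-(2-methyl-1,3-dioxolan-2-yl)-7'-[(triisopropylsilyl)oxy]-3',4'-dihydro-1'H-spiro[[1,3]dioxolane-2,2'-naphthalen]-5'-ol (2-ethylene ketal of 5-hydroxy-1,1-dimethyl-6-(2-methyl-1,3-dioxolan-2-yl)-7-[(triisopropylsilyl)oxy]-3,4-dihydronaphthalen-2(1H)-one) | CC1(c2c(O[Si](C(C)C)(C(C)C)C(C)C)cc3c(c2O)CCC2(OCCO2)C3(C)C)OCCO1 | intermediate
17 | 1',1'-dimethyl-6'-(2-methyl-1,3-dioxolan-2-yl)-7'-[(triisopropylsilyl)oxy]-3',4'-dihydro-1'H-spiro[[1,3]dioxolane-2,2'-naphthalen]-5'-yl acetate | CC1(c2c(O[Si](C(C)C)(C(C)C)C(C)C)cc3c(c2OC(C)=O)CCC2(OCCO2)C3(C)C)OCCO1 | intermediate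
18 | 1',1'-dimethyl-6'-(2-methyl-1,3-dioxolan-2-yl)-4'-oxo-7'-[(triisopropylsilyl)oxy]-3',4'-dihydro-1'H-spiro[[1,3]dioxolane-2,2'-naphthalen]-5'-yl acetate | CC1(c2c(O[Si](C(C)C)(C(C)C)C(C)C)cc3c(c2OC(C)=O)C(=O)CC2(OCCO2)C3(C)C)OCCO1 | intermediate
19 | 5',7'-dihydroxy-1',1'-dimethyl-6'-(2-methyl-1,3-dioxolan-2-yl)-1'H-spiro[[1,3]dioxolane-2,2'-naphthalen]-4'(3'H)-one (not isolated) | CC1(c2c(O)cc3c(c2O)C(=O)CC2(OCCO2)C3(C)C)OCCO1 | intermediate
20 | 7-acetyl-3,6,8-trihydroxy-4,4-dimethylnaphthalen-1(4H)-one | CC(=O)c1c(O)cc2c(c1O)C(=O)C=C(O)C2(C)C | intermediate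
21 | formaldehyde | C=O | starting material
22 | 2,2'-methylenebis[7-acetyl-3,6,8-trihydroxy-4,4-dimethylnaphthalen-1(4H)-one] | CC(=O)c1c(O)cc2c(c1O)C(=O)C(CC1=C(O)C(C)(C)c3cc(O)c(C(C)=O)c(O)c3C1=O)=C(O)C2(C)C | target

## Step count and least certain steps

Total step count: 11 (steps 1–4 for the diazo ketone, steps 5–6 for the siloxyalkyne, steps 7–11 after their union).
Longest linear sequence: 9 steps (1 to 22 through steps 1–4 and 7–11).

**Step 7 (key step).** The most likely failure is slow capture of the photogenerated vinylketene by the hindered siloxyalkyne, whose ketal substituent is inductively deactivating. Ketene dimerisation, O-acylation of the phenol already formed and secondary photolysis could then compete. The fallback makes the same ketene thermally, slowly and without light: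
- From 2, Peterson olefination with ethyl (trimethylsilyl)acetate and LiN(iPr)2 should give ethyl 2-(6,6-dimethyl-1,4-dioxaspiro[4.5]decan-7-ylidene)acetate F1.
- Saponification with LiOH gives 2-(6,6-dimethyl-1,4-dioxaspiro[4.5]decan-7-ylidene)acetic acid F2.
- Oxalyl chloride on the sodium salt of F2 gives 2-(6,6-dimethyl-1,4-dioxaspiro[4.5]decan-7-ylidene)acetyl chloride F3.
- Slow addition of Et3N to F3 and 11 in toluene at 80 °C effects 1,4-dehydrochlorination through the only γ-methylene. This gives vinylketene 12 at low stationary concentration, and the route is rejoined at 16 through 13–15.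

**Step 9.** The most likely failure is loss of site selectivity in the radical oxidation: attack at ether C–H bonds of the dioxolanes or on the electron-rich ring, or ionisation at C1 followed by elimination toward C2. The fallback makes that elimination deliberate:
- From 17, DDQ in dioxane should dehydrogenate the only position that can become an alkene, giving 1',1'-dimethyl-6'-(2-methyl-1,3-dioxolan-2-yl)-7'-[(triisopropylsilyl)oxy]-1'H-spiro[[1,3]dioxolane-2,2'-naphthalen]-5'-yl acetate F4.
- Mukaiyama hydration (Co(acac)2, PhSiH3, O2) places oxygen at the benzylic carbon through the benzylic radical, giving racemic 4'-hydroxy-1',1'-dimethyl-6'-(2-methyl-1,3-dioxolan-2-yl)-7'-[(triisopropylsilyl)oxy]-3',4'-dihydro-1'H-spiro[[1,3]dioxolane-2,2'-naphthalen]-5'-yl acetate F5.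
- F5 is oxidised without delay with Dess–Martin periodinane, returning to the route at 18.

**Step 11.** The most likely failure is loss of chemoselectivity of the one-pot condensation: attack of the methylene-dione by the aromatic C5 position, or multiple condensation giving unsymmetrical and oligomeric products. The fallback separates electrophile formation from coupling:
- From 20, dimethylmethyleneammonium iodide in MeCN should give the Mannich base 7-acetyl-2-[(dimethylamino)methyl]-3,6,8-trihydroxy-4,4-dimethylnaphthalen-1(4H)-one F6.
- Heating F6 with one further equivalent of 20 in EtOH releases dimethylamine, so the methylene-dione is generated only in the presence of its acceptor partner. The route is rejoined at 22.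

**Step 3.** The most likely failure is slow transmetalation at the neopentyl-type vinyl triflate, allowing hydrolysis or reduction of the triflate, or partial loss of the ketal during enol ether hydrolysis. The fallback avoids both the bulky stannane and the acid:
- From 3, aminocarbonylation (Pd(OAc)2, Xantphos, CO, MeNHOMe·HCl, Et3N, toluene, 80 °C) should give N-methoxy-N,6,6-trimethyl-1,4-dioxaspiro[4.5]dec-7-ene-7-carboxamide F7.
- MeMgBr in THF at 0 °C converts F7 to the methyl ketone, returning to the route at 5.

## Further compounds

F1 | step 7 | ethyl 2-(6,6-dimethyl-1,4-dioxaspiro[4.5]decan-7-ylidene)acetate (mixture of alkene isomers) | CCOC(=O)C=C1CCCC2(OCCO2)C1(C)C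
F2 | step 7 | 2-(6,6-dimethyl-1,4-dioxaspiro[4.5]decan-7-ylidene)acetic acid (mixture of alkene isomers) | OC(=O)C=C1CCCC2(OCCO2)C1(C)C
F3 | step 7 | 2-(6,6-dimethyl-1,4-dioxaspiro[4.5]decan-7-ylidene)acetyl chloride (mixture of alkene isomers) | O=C(Cl)C=C1CCCC2(OCCO2)C1(C)C
F4 | step 9 | 1',1'-dimethyl-6'-(2-methyl-1,3-dioxolan-2-yl)-7'-[(triisopropylsilyl)oxy]-1'H-spiro[[1,3]dioxolane-2,2'-naphthalen]-5'-yl acetate | CC1(c2c(O[Si](C(C)C)(C(C)C)C(C)C)cc3c(c2OC(C)=O)C=CC2(OCCO2)C3(C)C)OCCO1
F5 | step 9 | 4'-hydroxy-1',1'-dimethyl-6'-(2-methyl-1,3-dioxolan-2-yl)-7'-[(triisopropylsilyl)oxy]-3',4'-dihydro-1'H-spiro[[1,3]dioxolane-2,2'-naphthalen]-5'-yl acetate (racemic) | CC1(c2c(O[Si](C(C)C)(C(C)C)C(C)C)cc3c(c2OC(C)=O)C(O)CC2(OCCO2)C3(C)C)OCCO1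
F6 | step 11 | 7-acetyl-2-[(dimethylamino)methyl]-3,6,8-trihydroxy-4,4-dimethylnaphthalen-1(4H)-one | CC(=O)c1c(O)cc2c(c1O)C(=O)C(CN(C)C)=C(O)C2(C)C
F7 | step 3 | N-methoxy-N,6,6-trimethyl-1,4-dioxaspiro[4.5]dec-7-ene-7-carboxamide | CON(C)C(=O)C1=CCCC2(OCCO2)C1(C)C
A1 | alternative 1 | 2,2'-methylenebis(7-acetyl-6,8-dimethoxynaphthalene-1,3-diol) | CC(=O)c1c(OC)cc2cc(O)c(Cc3c(O)cc4cc(OC)c(C(C)=O)c(OC)c4c3O)c(O)c2c1OC
A2 | alternative 1 | 2,2'-methylenebis[7-acetyl-3-hydroxy-6,8-dimethoxy-4,4-dimethylnaphthalen-1(4H)-one] | CC(=O)c1c(OC)cc2c(c1OC)C(=O)C(CC1=C(O)C(C)(C)c3cc(OC)c(C(C)=O)c(OC)c3C1=O)=C(O)C2(C)C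
A3 | alternative 2 | 1-{2-[(tert-butyldimethylsilyl)oxy]-4-ethoxycyclohexa-1,3-dien-1-yl}-4,4-dimethylhex-5-yne-1,3-dione | CCOC1=CC(O[Si](C)(C)C(C)(C)C)=C(CC1)C(=O)CC(=O)C(C)(C)C#C
A4 | alternative 2 | 6-ethoxy-3,8-dihydroxy-4,4-dimethylnaphthalen-1(4H)-one | CCOc1cc(O)c2c(c1)C(C)(C)C(O)=CC2=O
A5 | alternative 3 | dimethyl 4,6-dimethoxy-5,5-dimethyl-2-oxocyclohexa-3,6-diene-1,3-dicarboxylate | COC(=O)C1=C(OC)C(C)(C)C(OC)=C(C(=O)OC)C1=O
A6 | alternative 3 | pentane-2,4-dione | CC(=O)CC(C)=O
A7 | alternative 3 | methyl 7-acetyl-6,8-dihydroxy-3-methoxy-4,4-dimethyl-1-oxo-1,4-dihydronaphthalene-2-carboxylate | CC(=O)c1c(O)cc2c(c1O)C(=O)C(C(=O)OC)=C(OC)C2(C)C
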